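The vessel was closed, stirred and isothermal, and I wanted to know how far its substrate got.

- Monday's: substrate 0.050 M; reagent 0.028 M; run made earlier
- flask: substrate 0.050 M; reagent 0.0550 M; time 2.0 min
Monday's run (percent of the substrate charged)

| time / s | substrate / % | target / % |
|---|---|---|
| 10.0 | 63.3 | 9.4 |
| 12.0 | 59.7 | 9.8 |

(readings scatter by 0.3 percentage points)
1. part of the substrate that has reacted at 2.0 min
2. share of the unused reagent that is free and not bound as idle adduct, at 2.0 min

I took one reagent per substrate, since two would have needed 0.0403 M by Monday's last reading, more than the 0.028 M charged. With a rate k·c(reagent)·c(substrate), the difference of the two concentrations stays constant and the integral closes: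

c(reagent)/c(substrate) = [start ratio]·exp(N), with N = k·(start excess of reagent)·t

Monday's last reading gave k = 2.86 M⁻¹ s⁻¹. For this flask that made 1.72, the lead number: the run time counted in time constants of the excess, here 69.9 s, its sign telling which charge goes first. Reading it off, I expected 1.95 % of the substrate left.

Monday's first reading gave 2.76 M⁻¹ s⁻¹, with which the same reckoning put 2.09 % of the substrate left in this flask, but the lead number says nothing of bound reagent.

The forecast said 96 % and 55 %, less reacted than my figure, noting “If binding ties up reagent, the late reaction slows”.

The flask gave 96.4 % and 57.9 %, with 0.00285 M of idle adduct at 2.00 min.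

    substrate + reagent → intermediate + by-product (k = 3.30 M⁻¹ s⁻¹)
    intermediate ⇌ target (K = 0.640, k = 0.400 s⁻¹)
    intermediate ⇌ isomer of the product (K = 2.00, k = 0.150 s⁻¹)
    reagent + by-product ⇌ idle adduct, settled at all times (K = 16.0 M⁻¹)

Counting bound reagent as unused, the substrate left in this flask corresponds to a lead number of 1.24, smaller than mine. The answer had moved 5 points at 0.0489 M of reagent, where N is −0.392. In a neighbour flask with 0.20 M of substrate, N is −49.8, so the reagent is the limiting reagent and the substrate reacted should stop at 27.5 %; that neighbour flask held 0 % of free reagent and 0 M of idle adduct at 2.00 min and gave 27.5 %.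

(The runs are calculated on assumed constants; scatter was added.)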